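**Retrosynthetic overview**
1. The target is read as four units, called from the top the top unit, the afzelechin unit, the third unit and the bottom unit (all 2R,3R; the C4–aryl bond is cis to 3-OH in the top and afzelechin units, trans in the third unit). The last operations are global hydrogenolysis and, before it, a double C3 inversion (oxidation, then LiBH(s-Bu)3) that turns two 3,4-trans catechin/afzelechin-type linkages into the all-cis ones.
2. Disconnection C4(afzelechin unit)–C8(third unit) gives a dimeric 4-alkoxy donor, top unit–afzelechin unit (from (+)-catechin and (+)-afzelechin, C4→C6 bond steered by a bromine cap at C8), and a third unit–bottom unit dimer.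
3. In the third unit–bottom unit dimer, ring C of the third unit (O1, C2, C3, C4, C4a, C8a) is not taken from a flavan. It is made by 5→6 ring expansion of a trans-2-aryl-2,3-dihydrobenzofuran-3-carbaldehyde dibenzyl acetal (1,2-shift of C2 onto the acetal carbon); the same event frees the C4 cation, which is arylated by C6 of the bottom unit.
4. Enabling feature: ring A of the third unit is phloroglucinol-type, with O1, O5 and O7 ortho/para to C4a, so C4 is a quinone-methide-stabilised cation next to the oxygenated C3. The same ring drives the earlier 6→5 phenonium contraction of (+)-catechin, which supplies the dihydrobenzofuran with C2 already set.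
5. Ring order: rings C of the top, afzelechin and bottom units come intact from the chiral pool; ring C of the third unit is contracted in step 3 and rebuilt in the key step; no other ring is formed.

Key step: step 9

Remark: α/β are used in the flavan sense (all 2-aryl groups α). (+)-Catechin, (−)-epicatechin and (+)-afzelechin are assumed to be bought as single enantiomers.

**Route**

Step 1
Reactants: 1 (+)-catechin
Product: 2 5,7,3',4'-tetra-O-benzyl-(+)-catechin
Conditions: BnBr (4.4 equiv), K2CO3, DMF, 0 °C → rt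
Reagents that add atoms: benzyl bromide, BrCc1ccccc1
Why: Williamson etherification of the four phenols, which are far more acidic than the secondary 3-OH, should leave C2 and C3 untouched.

Step 2
Reactants: 2 5,7,3',4'-tetra-O-benzyl-(+)-catechin
Product: 3 8-iodo-5,7,3',4'-tetra-O-benzyl-(+)-catechin
Conditions: N-iodosuccinimide (1.05 equiv), CH2Cl2, −20 °C → rt, dark
Reagents that add atoms: N-iodosuccinimide, O=C1CCC(=O)N1I
Why: Electrophilic aromatic iodination should go to C8 of ring A (between O1 and O7, less hindered than C6), by analogy with the C8-selective bromination of 5,7-di-O-benzylflavans; the iodide caps C8 in steps 9 and 16 and is the handle for step 10.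

Step 3
Reactants: 3 8-iodo-5,7,3',4'-tetra-O-benzyl-(+)-catechin
Product: 5 [(2S,3R)-4,6-bis(benzyloxy)-2-[3,4-bis(benzyloxy)phenyl]-7-iodo-2,3-dihydro-1-benzofuran-3-yl]methanol (2,3-trans), via 3-O-mesylate 4 (not isolated)
Conditions: MsCl, Et3N, CH2Cl2, 0 °C; then acetone–H2O (4:1), NaHCO3, 50 °C
Reagents that add atoms: water, O
Why: Aryl-participated solvolysis (phenonium-ion 1,2-aryl shift): the equatorial C3–OMs bond is antiperiplanar to C4–C4a, ipso attack of the trioxygenated ring A inverts C3, and water opens the spiro-cyclopropane at the primary carbon (old C4), which should give the ring-contracted 2,3-trans dihydrobenzofuran with C2 unchanged.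

Step 4
Reactants: 5 [(2S,3R)-4,6-bis(benzyloxy)-2-[3,4-bis(benzyloxy)phenyl]-7-iodo-2,3-dihydro-1-benzofuran-3-yl]methanol
Product: 6 (2S,3S)-4,6-bis(benzyloxy)-2-[3,4-bis(benzyloxy)phenyl]-7-iodo-2,3-dihydro-1-benzofuran-3-carbaldehyde (2,3-trans)
Conditions: Dess–Martin periodinane, CH2Cl2, 0 °C → rt; used crude
Reagents that add atoms: none
Why: Dess–Martin oxidation of the primary alcohol under non-basic conditions should avoid β-elimination of the aryloxy group and keep the trans configuration at the α-carbon, which is also the thermodynamic one.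

Step 5
Reactants: 6 (2S,3S)-4,6-bis(benzyloxy)-2-[3,4-bis(benzyloxy)phenyl]-7-iodo-2,3-dihydro-1-benzofuran-3-carbaldehyde
Product: 7 (2S,3S)-4,6-bis(benzyloxy)-3-[bis(benzyloxy)methyl]-2-[3,4-bis(benzyloxy)phenyl]-7-iodo-2,3-dihydro-1-benzofuran (2,3-trans)
Conditions: BnOSiMe3 (2.5 equiv), Me3SiOTf (2 mol %), CH2Cl2, −78 °C; pyridine quench
Reagents that add atoms: benzyloxytrimethylsilane, C[Si](C)(C)OCc1ccccc1
Why: Noyori acetalisation at −78 °C, where the excess silyl ether captures the oxocarbenium ion before it can rearrange, should give the dibenzyl acetal without touching C2 or C3 (any 3,4-bis(benzyloxy)flavan formed by premature shift of C2 would enter step 9 through the same cation).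

Step 6
Reactants: 8 (−)-epicatechin
Product: 9 5,7,3',4'-tetra-O-benzyl-(−)-epicatechin
Conditions: BnBr (4.4 equiv), K2CO3, DMF, 0 °C → rt
Reagents that add atoms: benzyl bromide, BrCc1ccccc1
Why: Williamson etherification of the four phenols only, as in step 1, with no stereocentre involved.

Step 7
Reactants: 9 5,7,3',4'-tetra-O-benzyl-(−)-epicatechin
Product: 10 8-bromo-5,7,3',4'-tetra-O-benzyl-(−)-epicatechin
Conditions: N-bromosuccinimide (1.0 equiv), CH2Cl2, −78 °C → rt
Reagents that add atoms: N-bromosuccinimide, O=C1CCC(=O)N1Br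
Why: Electrophilic aromatic bromination is known to be C8-selective on 5,7-di-O-benzylflavans; the bromine blocks C8 so that the bottom unit can only react at C6.

Step 8
Reactants: 10 8-bromo-5,7,3',4'-tetra-O-benzyl-(−)-epicatechin
Product: 11 8-bromo-3,5,7,3',4'-penta-O-benzyl-(−)-epicatechin
Conditions: NaH, BnBr, DMF, 0 °C → rt
Reagents that add atoms: benzyl bromide, BrCc1ccccc1
Why: Williamson etherification of the 3-OH protects it against the later oxidation of step 20 without touching C2 or C3.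

Step 9
Reactants: 7 (2S,3S)-4,6-bis(benzyloxy)-3-[bis(benzyloxy)methyl]-2-[3,4-bis(benzyloxy)phenyl]-7-iodo-2,3-dihydro-1-benzofuran; 11 8-bromo-3,5,7,3',4'-penta-O-benzyl-(−)-epicatechin (2.5 equiv)
Product: 13 8-iodo-3,5,7,3',4'-penta-O-benzylepicatechin-(4β→6)-8-bromo-3,5,7,3',4'-penta-O-benzylepicatechin (third unit–bottom unit dimer), via flavan-4-ylium triflate 12 (not isolated)
Conditions: Me3SiOTf (0.3 equiv), 4 Å MS, CH2Cl2, −78 → −30 °C; Et3N quench
Reagents that add atoms: none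
Why: Proposed new method: Me3SiOTf ionises the dibenzyl acetal to an O-benzyl oxocarbenium ion, and C2 of the dihydrobenzofuran then shifts suprafacially from the ring carbon C3 to the oxocarbenium carbon (Wagner–Meerwein 1,2-shift, the first half of the acid-catalysed aldehyde–ketone rearrangement and the reverse of a Meinwald-type ring contraction); the shift should be downhill because the cation left behind (flavan C4) is the O1/O5/O7-stabilised quinone-methide cation 12 that every 4-alkoxyflavan donor gives. The six-membered ring therefore closes not by cyclisation but by 5→6 ring expansion through this three-centre shift, with C2 migrating with retention so that its configuration comes unchanged from (+)-catechin. C3 is set in the shift: the rotamer in which the OBn group of the oxocarbenium ion points away from ring A and its peri-benzyloxy group should be preferred, and in the trans-configured precursor this places 3-OBn cis to the 2-aryl group (epicatechin series). C4 is set by Friedel–Crafts attack of C6 of 11 on 12 anti to the pseudoaxial 3-OBn (4β, 3,4-trans), the known course of epicatechin-derived C4 cations in Me3SiOTf-mediated couplings of 4-alkoxyflavans, which are the closest known reaction type. The step needs the shift of C2 to beat direct arylation of the oxocarbenium ion and the 1,2-hydride shift from C3 (C2 is an α-aryl-α-aryloxy carbon of high migratory aptitude, its shift alone relieves the strain of the five-membered ring, the hindered nucleophile is slow at a neopentyl-type carbon, and any 4-OBn flavan formed by return of BnOSiMe3 re-ionises to 12), C6 over C8 of the bottom unit (bromine cap), and cross-coupling over self-condensation (iodine cap at C8 of the third unit, excess 11).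

Step 10
Reactants: 13 8-iodo-3,5,7,3',4'-penta-O-benzylepicatechin-(4β→6)-8-bromo-3,5,7,3',4'-penta-O-benzylepicatechin
Product: 15 3,5,7,3',4'-penta-O-benzylepicatechin-(4β→6)-8-bromo-3,5,7,3',4'-penta-O-benzylepicatechin, via arylmagnesium chloride 14 (not isolated)
Conditions: i-PrMgCl·LiCl (1.3 equiv), THF, −20 → 0 °C; then MeOH
Reagents that add atoms: none
Why: Iodine–magnesium exchange should occur only at the aryl iodide (the electron-rich aryl bromide of the bottom unit exchanges far more slowly), and protonation frees C8 of the third unit as the nucleophilic site for step 18.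

Step 11
Reactants: 3 8-iodo-5,7,3',4'-tetra-O-benzyl-(+)-catechin
Product: 16 (2R,3S,4S)-8-iodo-4-(2-ethoxyethoxy)-5,7,3',4'-tetra-O-benzylcatechin (4β-ether)
Conditions: DDQ (2 equiv), 2-ethoxyethanol (5 equiv), CH2Cl2, rt
Reagents that add atoms: 2-ethoxyethanol, CCOCCO
Why: DDQ benzylic oxidation (hydride abstraction at C4 assisted by O5/O7, alcohol capture of the cation) should give the 4β-ether typical of the catechin series; the C4 configuration is lost again in step 16.

Step 12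
Reactants: 16 (2R,3S,4S)-8-iodo-4-(2-ethoxyethoxy)-5,7,3',4'-tetra-O-benzylcatechin
Product: 17 3-O-acetyl-8-iodo-4β-(2-ethoxyethoxy)-5,7,3',4'-tetra-O-benzylcatechin
Conditions: Ac2O, DMAP (cat.), pyridine, rt
Reagents that add atoms: acetic anhydride, CC(=O)OC(C)=O
Why: DMAP-catalysed acetylation of the 3-OH installs the participating group that later directs attack to the α-face.

Step 13
Reactants: 18 (+)-afzelechin
Product: 19 5,7,4'-tri-O-benzyl-(+)-afzelechin
Conditions: BnBr (3.3 equiv), K2CO3, DMF, 0 °C → rt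
Reagents that add atoms: benzyl bromide, BrCc1ccccc1
Why: Williamson etherification of the three phenols only, with no stereocentre involved.

Step 14
Reactants: 19 5,7,4'-tri-O-benzyl-(+)-afzelechin
Product: 20 8-bromo-5,7,4'-tri-O-benzyl-(+)-afzelechin
Conditions: N-bromosuccinimide (1.0 equiv), CH2Cl2, −78 °C → rt
Reagents that add atoms: N-bromosuccinimide, O=C1CCC(=O)N1Br
Why: C8-selective electrophilic bromination blocks C8 of the afzelechin unit so that the top unit must enter at C6.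

Step 15
Reactants: 20 8-bromo-5,7,4'-tri-O-benzyl-(+)-afzelechin
Product: 21 3-O-acetyl-8-bromo-5,7,4'-tri-O-benzyl-(+)-afzelechin
Conditions: Ac2O, DMAP (cat.), pyridine, rt
Reagents that add atoms: acetic anhydride, CC(=O)OC(C)=O
Why: Acetylation gives the 3-OAc that distinguishes the top and afzelechin units from the O-benzylated third and bottom units and acts as participating group in step 18.

Step 16
Reactants: 17 3-O-acetyl-8-iodo-4β-(2-ethoxyethoxy)-5,7,3',4'-tetra-O-benzylcatechin; 21 3-O-acetyl-8-bromo-5,7,4'-tri-O-benzyl-(+)-afzelechin (2.5 equiv)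
Product: 22 3-O-acetyl-8-iodo-5,7,3',4'-tetra-O-benzylcatechin-(4α→6)-3-O-acetyl-8-bromo-5,7,4'-tri-O-benzylafzelechin (top unit–afzelechin unit dimer)
Conditions: Me3SiOTf (0.5 equiv), CH2Cl2, −78 °C
Reagents that add atoms: none
Why: Lewis-acid-mediated Friedel–Crafts flavan coupling: the 4-alkoxy group ionises, the β-oriented 3-OAc shields the β-face as a bridged 1,3-dioxolan-2-ylium ion so that the arene adds from the α-face (4α, 3,4-trans), and the bromine at C8 of 21 leaves C6 as the only site, self-condensation of 17 being held back by its iodine cap and the excess of 21.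

Step 17
Reactants: 22 top unit–afzelechin unit dimer diacetate
Product: 23 3-O-acetyl-8-iodo-5,7,3',4'-tetra-O-benzylcatechin-(4α→6)-3-O-acetyl-8-bromo-4β-(2-ethoxyethoxy)-5,7,4'-tri-O-benzylafzelechin
Conditions: DDQ (2 equiv), 2-ethoxyethanol (5 equiv), CH2Cl2, rt
Reagents that add atoms: 2-ethoxyethanol, CCOCCO
Why: DDQ benzylic oxidation should take place at the only benzylic methylene, C4 of the afzelechin unit, because the C4–H of the top unit is a buried methine between two ortho-benzyloxy groups; the new C4 configuration is irrelevant.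

Step 18
Reactants: 23 dimeric 4-(2-ethoxyethoxy) donor; 15 third unit–bottom unit dimer
Product: 24 protected tetramer diacetate
Conditions: Me3SiOTf (0.5 equiv), CH2Cl2, −78 → −40 °C
Reagents that add atoms: none
Why: The same Friedel–Crafts coupling: acetate participation at C3 of the afzelechin unit sends C8 of the third unit (the most nucleophilic and least hindered free position of 15) to the α-face, which should give the 4α→8 bond 3,4-trans.

Step 19
Reactants: 24 protected tetramer diacetate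
Product: 25 bis-deacetylated tetramer (both free 3-OH β)
Conditions: NaOMe (cat.), MeOH–THF, 40 °C
Reagents that add atoms: none
Why: Zemplén transesterification removes both acetates and leaves benzyl ethers, aryl halides and all stereocentres untouched.

Step 20
Reactants: 25 bis-deacetylated tetramer
Product: 26 bis(flavan-3-one) tetramer
Conditions: Dess–Martin periodinane (4 equiv), CH2Cl2, rt
Reagents that add atoms: none
Why: Dess–Martin oxidation of the two free secondary alcohols gives the diketone; the flanking C2 and C4 aryl groups are cis-diequatorial, the thermodynamically favoured arrangement, so enolisation should not erode them.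

Step 21
Reactants: 26 bis(flavan-3-one) tetramer
Product: 27 protected target
Conditions: LiBH(s-Bu)3 (4 equiv), LiBr, THF, −78 °C; aqueous work-up
Reagents that add atoms: none
Why: Bulky-hydride reduction: hydride should reach each ketone from the β-face, anti to the two α-oriented flanking aryl groups (equatorial attack), giving the axial α-alcohols and hence the all-cis top and afzelechin units, as in the known flavan-3-one to epi-series reduction.

Step 22
Reactants: 27 protected target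
Product: 28 the target
Conditions: H2 (1 atm), Pd(OH)2/C, Et3N (3.3 equiv), THF–MeOH–H2O, rt
Reagents that add atoms: none
Why: Catalytic hydrogenolysis should cleave the three aryl–halogen bonds first (Et3N, used only in the amount needed to take up HBr and HI, is thereby turned into its salts and no longer slows debenzylation) and then the seventeen benzyl ethers, without affecting the acid-labile interflavan bonds or any stereocentre.

**Compound list**

1 | (+)-catechin, (2R,3S) | O[C@H]1Cc2c(O)cc(O)cc2O[C@@H]1c1ccc(O)c(O)c1 | starting material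
2 | 5,7,3',4'-tetra-O-benzyl-(+)-catechin | O[C@H]1Cc2c(OCc3ccccc3)cc(OCc3ccccc3)cc2O[C@@H]1c1ccc(OCc2ccccc2)c(OCc2ccccc2)c1 | intermediate
3 | 8-iodo-5,7,3',4'-tetra-O-benzyl-(+)-catechin | O[C@H]1Cc2c(OCc3ccccc3)cc(OCc3ccccc3)c(I)c2O[C@@H]1c1ccc(OCc2ccccc2)c(OCc2ccccc2)c1 | intermediate
4 | 8-iodo-5,7,3',4'-tetra-O-benzyl-(+)-catechin 3-O-methanesulfonate | CS(=O)(=O)O[C@H]1Cc2c(OCc3ccccc3)cc(OCc3ccccc3)c(I)c2O[C@@H]1c1ccc(OCc2ccccc2)c(OCc2ccccc2)c1 | intermediate (not isolated)
5 | [(2S,3R)-4,6-bis(benzyloxy)-2-[3,4-bis(benzyloxy)phenyl]-7-iodo-2,3-dihydro-1-benzofuran-3-yl]methanol, 2,3-trans | OC[C@@H]1[C@@H](c2ccc(OCc3ccccc3)c(OCc3ccccc3)c2)Oc2c(I)c(OCc3ccccc3)cc(OCc3ccccc3)c12 | intermediate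
6 | (2S,3S)-4,6-bis(benzyloxy)-2-[3,4-bis(benzyloxy)phenyl]-7-iodo-2,3-dihydro-1-benzofuran-3-carbaldehyde, 2,3-trans | O=C[C@@H]1[C@@H](c2ccc(OCc3ccccc3)c(OCc3ccccc3)c2)Oc2c(I)c(OCc3ccccc3)cc(OCc3ccccc3)c12 | intermediate
7 | (2S,3S)-4,6-bis(benzyloxy)-3-[bis(benzyloxy)methyl]-2-[3,4-bis(benzyloxy)phenyl]-7-iodo-2,3-dihydro-1-benzofuran, 2,3-trans | C(OCc1ccccc1)(OCc1ccccc1)[C@@H]1[C@@H](c2ccc(OCc3ccccc3)c(OCc3ccccc3)c2)Oc2c(I)c(OCc3ccccc3)cc(OCc3ccccc3)c12 | intermediate
8 | (−)-epicatechin, (2R,3R) | O[C@@H]1Cc2c(O)cc(O)cc2O[C@@H]1c1ccc(O)c(O)c1 | starting material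
9 | 5,7,3',4'-tetra-O-benzyl-(−)-epicatechin | O[C@@H]1Cc2c(OCc3ccccc3)cc(OCc3ccccc3)cc2O[C@@H]1c1ccc(OCc2ccccc2)c(OCc2ccccc2)c1 | intermediate
10 | 8-bromo-5,7,3',4'-tetra-O-benzyl-(−)-epicatechin | O[C@@H]1Cc2c(OCc3ccccc3)cc(OCc3ccccc3)c(Br)c2O[C@@H]1c1ccc(OCc2ccccc2)c(OCc2ccccc2)c1 | intermediate
11 | 8-bromo-3,5,7,3',4'-penta-O-benzyl-(−)-epicatechin | O(Cc1ccccc1)[C@@H]1Cc2c(OCc3ccccc3)cc(OCc3ccccc3)c(Br)c2O[C@@H]1c1ccc(OCc2ccccc2)c(OCc2ccccc2)c1 | intermediate
12 | (2R,3R)-3,5,7-tris(benzyloxy)-2-[3,4-bis(benzyloxy)phenyl]-8-iodochroman-4-ylium triflate (3-OBn cis to 2-aryl) | O(Cc1ccccc1)[C@@H]1[CH+]c2c(OCc3ccccc3)cc(OCc3ccccc3)c(I)c2O[C@@H]1c1ccc(OCc2ccccc2)c(OCc2ccccc2)c1.[O-]S(=O)(=O)C(F)(F)F | intermediate (not isolated)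
13 | 8-iodo-3,5,7,3',4'-penta-O-benzylepicatechin-(4β→6)-8-bromo-3,5,7,3',4'-penta-O-benzylepicatechin | O(Cc1ccccc1)[C@@H]1[C@@H](c3c(OCc5ccccc5)c(Br)c4c(c3OCc5ccccc5)C[C@@H](OCc5ccccc5)[C@@H](c3ccc(OCc5ccccc5)c(OCc5ccccc5)c3)O4)c2c(OCc3ccccc3)cc(OCc3ccccc3)c(I)c2O[C@@H]1c1ccc(OCc2ccccc2)c(OCc2ccccc2)c1 | intermediate
14 | C8-chloromagnesio derivative of the third unit–bottom unit dimer (magnesium in place of iodine) | O(Cc1ccccc1)[C@@H]1[C@@H](c3c(OCc5ccccc5)c(Br)c4c(c3OCc5ccccc5)C[C@@H](OCc5ccccc5)[C@@H](c3ccc(OCc5ccccc5)c(OCc5ccccc5)c3)O4)c2c(OCc3ccccc3)cc(OCc3ccccc3)c([Mg]Cl)c2O[C@@H]1c1ccc(OCc2ccccc2)c(OCc2ccccc2)c1 | intermediate (not isolated)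
15 | 3,5,7,3',4'-penta-O-benzylepicatechin-(4β→6)-8-bromo-3,5,7,3',4'-penta-O-benzylepicatechin | O(Cc1ccccc1)[C@@H]1[C@@H](c3c(OCc5ccccc5)c(Br)c4c(c3OCc5ccccc5)C[C@@H](OCc5ccccc5)[C@@H](c3ccc(OCc5ccccc5)c(OCc5ccccc5)c3)O4)c2c(OCc3ccccc3)cc(OCc3ccccc3)cc2O[C@@H]1c1ccc(OCc2ccccc2)c(OCc2ccccc2)c1 | intermediate
16 | (2R,3S,4S)-8-iodo-4-(2-ethoxyethoxy)-5,7,3',4'-tetra-O-benzylcatechin (4β-ether, 3-OH free) | O[C@H]1[C@@H](OCCOCC)c2c(OCc3ccccc3)cc(OCc3ccccc3)c(I)c2O[C@@H]1c1ccc(OCc2ccccc2)c(OCc2ccccc2)c1 | intermediate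
17 | 3-O-acetyl-8-iodo-4β-(2-ethoxyethoxy)-5,7,3',4'-tetra-O-benzylcatechin | CC(=O)O[C@H]1[C@@H](OCCOCC)c2c(OCc3ccccc3)cc(OCc3ccccc3)c(I)c2O[C@@H]1c1ccc(OCc2ccccc2)c(OCc2ccccc2)c1 | intermediate
18 | (+)-afzelechin, (2R,3S) | O[C@H]1Cc2c(O)cc(O)cc2O[C@@H]1c1ccc(O)cc1 | starting material
19 | 5,7,4'-tri-O-benzyl-(+)-afzelechin | O[C@H]1Cc2c(OCc3ccccc3)cc(OCc3ccccc3)cc2O[C@@H]1c1ccc(OCc2ccccc2)cc1 | intermediate
20 | 8-bromo-5,7,4'-tri-O-benzyl-(+)-afzelechin | O[C@H]1Cc2c(OCc3ccccc3)cc(OCc3ccccc3)c(Br)c2O[C@@H]1c1ccc(OCc2ccccc2)cc1 | intermediate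
21 | 3-O-acetyl-8-bromo-5,7,4'-tri-O-benzyl-(+)-afzelechin | CC(=O)O[C@H]1Cc2c(OCc3ccccc3)cc(OCc3ccccc3)c(Br)c2O[C@@H]1c1ccc(OCc2ccccc2)cc1 | intermediate
22 | 3-O-acetyl-8-iodo-5,7,3',4'-tetra-O-benzylcatechin-(4α→6)-3-O-acetyl-8-bromo-5,7,4'-tri-O-benzylafzelechin | CC(=O)O[C@H]1Cc2c(OCc3ccccc3)c([C@@H]4c5c(OCc6ccccc6)cc(OCc6ccccc6)c(I)c5O[C@H](c5ccc(OCc6ccccc6)c(OCc6ccccc6)c5)[C@H]4OC(C)=O)c(OCc3ccccc3)c(Br)c2O[C@@H]1c1ccc(OCc2ccccc2)cc1 | intermediate
23 | 3-O-acetyl-8-iodo-5,7,3',4'-tetra-O-benzylcatechin-(4α→6)-3-O-acetyl-8-bromo-4β-(2-ethoxyethoxy)-5,7,4'-tri-O-benzylafzelechin | CC(=O)O[C@H]1[C@@H](OCCOCC)c2c(OCc3ccccc3)c([C@@H]4c5c(OCc6ccccc6)cc(OCc6ccccc6)c(I)c5O[C@H](c5ccc(OCc6ccccc6)c(OCc6ccccc6)c5)[C@H]4OC(C)=O)c(OCc3ccccc3)c(Br)c2O[C@@H]1c1ccc(OCc2ccccc2)cc1 | intermediate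
24 | protected tetramer diacetate | CC(=O)O[C@H]1[C@H](c3c(OCc5ccccc5)cc(OCc5ccccc5)c4c3O[C@H](c3ccc(OCc5ccccc5)c(OCc5ccccc5)c3)[C@H](OCc5ccccc5)[C@H]4c3c(OCc5ccccc5)c(Br)c4c(c3OCc5ccccc5)C[C@@H](OCc5ccccc5)[C@@H](c3ccc(OCc5ccccc5)c(OCc5ccccc5)c3)O4)c2c(OCc3ccccc3)c([C@@H]4c5c(OCc6ccccc6)cc(OCc6ccccc6)c(I)c5O[C@H](c5ccc(OCc6ccccc6)c(OCc6ccccc6)c5)[C@H]4OC(C)=O)c(OCc3ccccc3)c(Br)c2O[C@@H]1c1ccc(OCc2ccccc2)cc1 | intermediate
25 | bis-deacetylated tetramer (free β-3-OH in the top unit and in the afzelechin unit) | O[C@H]1[C@H](c3c(OCc5ccccc5)cc(OCc5ccccc5)c4c3O[C@H](c3ccc(OCc5ccccc5)c(OCc5ccccc5)c3)[C@H](OCc5ccccc5)[C@H]4c3c(OCc5ccccc5)c(Br)c4c(c3OCc5ccccc5)C[C@@H](OCc5ccccc5)[C@@H](c3ccc(OCc5ccccc5)c(OCc5ccccc5)c3)O4)c2c(OCc3ccccc3)c([C@@H]4c5c(OCc6ccccc6)cc(OCc6ccccc6)c(I)c5O[C@H](c5ccc(OCc6ccccc6)c(OCc6ccccc6)c5)[C@H]4O)c(OCc3ccccc3)c(Br)c2O[C@@H]1c1ccc(OCc2ccccc2)cc1 | intermediate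
26 | bis(flavan-3-one) tetramer (3-keto group in the top unit and in the afzelechin unit) | O=C1[C@H](c3c(OCc5ccccc5)cc(OCc5ccccc5)c4c3O[C@H](c3ccc(OCc5ccccc5)c(OCc5ccccc5)c3)[C@H](OCc5ccccc5)[C@H]4c3c(OCc5ccccc5)c(Br)c4c(c3OCc5ccccc5)C[C@@H](OCc5ccccc5)[C@@H](c3ccc(OCc5ccccc5)c(OCc5ccccc5)c3)O4)c2c(OCc3ccccc3)c([C@@H]4c5c(OCc6ccccc6)cc(OCc6ccccc6)c(I)c5O[C@H](c5ccc(OCc6ccccc6)c(OCc6ccccc6)c5)C4=O)c(OCc3ccccc3)c(Br)c2O[C@@H]1c1ccc(OCc2ccccc2)cc1 | intermediate
27 | protected target (free α-3-OH in the top unit and in the afzelechin unit) | O[C@@H]1[C@H](c3c(OCc5ccccc5)cc(OCc5ccccc5)c4c3O[C@H](c3ccc(OCc5ccccc5)c(OCc5ccccc5)c3)[C@H](OCc5ccccc5)[C@H]4c3c(OCc5ccccc5)c(Br)c4c(c3OCc5ccccc5)C[C@@H](OCc5ccccc5)[C@@H](c3ccc(OCc5ccccc5)c(OCc5ccccc5)c3)O4)c2c(OCc3ccccc3)c([C@@H]4c5c(OCc6ccccc6)cc(OCc6ccccc6)c(I)c5O[C@H](c5ccc(OCc6ccccc6)c(OCc6ccccc6)c5)[C@@H]4O)c(OCc3ccccc3)c(Br)c2O[C@@H]1c1ccc(OCc2ccccc2)cc1 | intermediate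
28 | CNP0103636.2 | Oc1ccc([C@H]2Oc3cc(O)c([C@@H]4c5c(O)cc(O)cc5O[C@H](c5ccc(O)c(O)c5)[C@@H]4O)c(O)c3[C@@H](c3c(O)cc(O)c4c3O[C@H](c3ccc(O)c(O)c3)[C@H](O)[C@H]4c3c(O)cc4c(c3O)C[C@@H](O)[C@@H](c3ccc(O)c(O)c3)O4)[C@H]2O)cc1 | target

**Step count and risks**

Total step count: 22. Longest linear sequence: 12 steps (steps 1, 2, 3, 4, 5, 9, 10, 18, 19, 20, 21, 22).

The three steps most likely to fail:

Step 9 (new method). The shift of C2 may lose to direct arylation of the oxocarbenium ion, to a 1,2-hydride shift from C3 followed by aromatisation of the five-membered ring, or to ionisation of the C2–O1 bond, or the facial bias at C3 may be low. Fallback, known chemistry only: set out from 9. Iodination at C8 with N-iodosuccinimide gives 8-iodo-5,7,3',4'-tetra-O-benzylepicatechin F1. Benzylation of the 3-OH (NaH, BnBr) gives the pentabenzyl ether F2. DDQ oxidation in the presence of 2-ethoxyethanol gives the 4β-(2-ethoxyethoxy) donor F3. Coupling of F3 with 11 (Me3SiOTf, CH2Cl2, −78 °C) goes through the same cation 12 and, by the established 3,4-trans course of epicatechin donors, comes back to the route at 13.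

Step 17. DDQ may abstract the doubly benzylic C4–H of the top unit instead of a C4–H of the afzelechin unit, or may fail on the halogenated, crowded ring. Fallback with a pre-installed, orthogonally activated leaving group: set out from 21. DDQ and 2-ethoxyethanol give the monomeric 4β-(2-ethoxyethoxy) acetate F4. Exchange with 2,6-dimethylbenzenethiol (BF3·OEt2, −78 → 0 °C, acetate participation) gives the 4α-arylthio ether F5, which is inert to hard Lewis acids. BF3·OEt2-mediated coupling of 17 with F5 at C6 (−78 °C) gives the dimeric thioether F6. Thiophilic activation of F6 with AgOSO2CF3 in the presence of 15 (CH2Cl2, −40 °C) comes back to the route at 24, replacing steps 16–18.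

Step 3. The sulfonate may ionise with participation of O1 instead of C4a, or water may open the phenonium ion at C3 and return 3. Fallback by oxidative rearrangement of an alkene instead of solvolysis: set out from 3. DDQ in wet CH2Cl2 gives the 3,4-cis diol F7 (4β-OH). 1,1'-Thiocarbonyldiimidazole (toluene, 80 °C) gives the cyclic thionocarbonate F8. Corey–Winter elimination with 1,3-dimethyl-2-phenyl-1,3,2-diazaphospholidine (40 °C) gives the flav-3-ene F9. Ring contraction of its styrene-type double bond with the trivalent iodine reagent PhI(OH)OTs in benzyl alcohol–CH2Cl2 at −20 °C (addition of iodine at C3 anti to the 2-aryl group, 1,2-shift of ring A from C4 to C3, as in the contraction of 1,2-dihydronaphthalenes to indane acetals) comes back to the route at 7, replacing steps 3–5.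

**Further compounds**

F1 | step 9 | 8-iodo-5,7,3',4'-tetra-O-benzyl-(−)-epicatechin | O[C@@H]1Cc2c(OCc3ccccc3)cc(OCc3ccccc3)c(I)c2O[C@@H]1c1ccc(OCc2ccccc2)c(OCc2ccccc2)c1
F2 | step 9 | 8-iodo-3,5,7,3',4'-penta-O-benzyl-(−)-epicatechin | O(Cc1ccccc1)[C@@H]1Cc2c(OCc3ccccc3)cc(OCc3ccccc3)c(I)c2O[C@@H]1c1ccc(OCc2ccccc2)c(OCc2ccccc2)c1
F3 | step 9 | 8-iodo-4β-(2-ethoxyethoxy)-3,5,7,3',4'-penta-O-benzylepicatechin (3,4-trans) | O(Cc1ccccc1)[C@@H]1[C@@H](OCCOCC)c2c(OCc3ccccc3)cc(OCc3ccccc3)c(I)c2O[C@@H]1c1ccc(OCc2ccccc2)c(OCc2ccccc2)c1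
F4 | step 17 | 3-O-acetyl-8-bromo-4β-(2-ethoxyethoxy)-5,7,4'-tri-O-benzylafzelechin | CC(=O)O[C@H]1[C@@H](OCCOCC)c2c(OCc3ccccc3)cc(OCc3ccccc3)c(Br)c2O[C@@H]1c1ccc(OCc2ccccc2)cc1
F5 | step 17 | 3-O-acetyl-8-bromo-4α-(2,6-dimethylphenylthio)-5,7,4'-tri-O-benzylafzelechin (3,4-trans) | CC(=O)O[C@H]1[C@H](Sc3c(C)cccc3C)c2c(OCc3ccccc3)cc(OCc3ccccc3)c(Br)c2O[C@@H]1c1ccc(OCc2ccccc2)cc1
F6 | step 17 | 3-O-acetyl-8-iodo-tetra-O-benzylcatechin-(4α→6)-3-O-acetyl-8-bromo-4α-(2,6-dimethylphenylthio)-tri-O-benzylafzelechin | CC(=O)O[C@H]1[C@H](Sc3c(C)cccc3C)c2c(OCc3ccccc3)c([C@@H]4c5c(OCc6ccccc6)cc(OCc6ccccc6)c(I)c5O[C@H](c5ccc(OCc6ccccc6)c(OCc6ccccc6)c5)[C@H]4OC(C)=O)c(OCc3ccccc3)c(Br)c2O[C@@H]1c1ccc(OCc2ccccc2)cc1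
F7 | step 3 | 8-iodo-5,7,3',4'-tetra-O-benzylcatechin-4β-ol (3,4-cis diol) | O[C@H]1[C@@H](O)c2c(OCc3ccccc3)cc(OCc3ccccc3)c(I)c2O[C@@H]1c1ccc(OCc2ccccc2)c(OCc2ccccc2)c1
F8 | step 3 | cyclic 3,4-thionocarbonate of F7 | S=C1O[C@H]2[C@@H](O1)c1c(OCc3ccccc3)cc(OCc3ccccc3)c(I)c1O[C@@H]2c1ccc(OCc2ccccc2)c(OCc2ccccc2)c1
F9 | step 3 | (2S)-5,7-bis(benzyloxy)-2-[3,4-bis(benzyloxy)phenyl]-8-iodo-2H-chromene (flav-3-ene, C2 as in 3) | C1=Cc2c(OCc3ccccc3)cc(OCc3ccccc3)c(I)c2O[C@@H]1c1ccc(OCc2ccccc2)c(OCc2ccccc2)c1
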